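**Retrosynthetic overview**
1. Target ⇐ Si–O cleavage ⇐ eleven-membered ring closed last by Ni/Cr coupling of a C1 alkenyl triflate with the C14 aldehyde (C1–C14 bond).
2. C2/C3 trans-diacetate, C15 methyl and C1 triflate all derive from one C1 enone (epoxidation then acetate opening; enolate methylation; O-triflation). The side chain (acrolein + crotylboronate) is joined at C8–C9 by B-alkyl Suzuki coupling.
3. cis-Hydrindenone with C4, C16 and C7 set in one step ⇐ Cu-catalysed enantioselective borylative cyclisation of a prochiral allenyl cyclohexadienone, which also delivers the C8=C19 methylene as an alkenyl boronate.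
4. Allenyl dienone ⇐ oxidative dearomatising para-allylation of p-cresol, then allyl → aldehyde → alkyne → allene.
5. Ring order: six-membered ring (from the arene) → cyclopentane (key step) → eleven-membered ring (last).

Assumption: atoms carry trinervitane-type numbering (six-membered ring C1–C4, C16, C15; cyclopentane C4–C7, C16; bridge C8–C14; C19 = exocyclic CH2), β is the face of the C4 methyl, and the antipode of a chiral catalyst is used if its sense of induction turns out opposite.

**Step 1**
Reactants: 1 p-cresol (4-methylphenol); 2 allyltrimethylsilane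
Product: 3 4-allyl-4-methylcyclohexa-2,5-dien-1-one
Conditions: PhI(OAc)2 (1.2 equiv), 2 (4 equiv), (CF3)2CHOH, −10 °C to rt
Reagents that add atoms: none
Why: Oxidative dearomatisation (oxidative Hosomi–Sakurai-type para-allylation): the trivalent-iodine oxidant turns the phenol into a phenoxenium equivalent that the allylsilane captures at the methyl-bearing para carbon, creating quaternary C4, which is still prochiral.

**Step 2**
Reactants: 3 4-allyl-4-methylcyclohexa-2,5-dien-1-one
Product: 4 3-(1-methyl-4-oxocyclohexa-2,5-dien-1-yl)propanal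
Conditions: PdCl2(PhCN)2 (10 mol%), CuCl2·2H2O (10 mol%), AgNO2 (5 mol%), O2 (1 atm), t-BuOH/MeNO2 15:1, rt
Reagents that add atoms: dioxygen, O=O
Why: Nitrite-modified, aldehyde-selective (anti-Markovnikov) Wacker oxidation of the only electron-rich terminal alkene; the electron-poor dienone alkenes are inert.

**Step 3**
Reactants: 4 3-(1-methyl-4-oxocyclohexa-2,5-dien-1-yl)propanal
Product: 5 4-(but-3-yn-1-yl)-4-methylcyclohexa-2,5-dien-1-one
Conditions: dimethyl (1-diazo-2-oxopropyl)phosphonate (1.3 equiv), K2CO3 (2 equiv), MeOH, 0 °C to rt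
Reagents that add atoms: dimethyl (1-diazo-2-oxopropyl)phosphonate, CC(=O)C(=[N+]=[N-])P(=O)(OC)OC
Why: Ohira–Bestmann (Seyferth–Gilbert) homologation converts the aldehyde into the terminal alkyne (adds C8) under conditions mild enough for the dienone.

**Step 4**
Reactants: 5 4-(but-3-yn-1-yl)-4-methylcyclohexa-2,5-dien-1-one
Product: 6 4-methyl-4-(penta-3,4-dien-1-yl)cyclohexa-2,5-dien-1-one
Conditions: (CH2O)n (2.5 equiv), CuI (0.5 equiv), Cy2NH (1.8 equiv), dioxane, reflux
Reagents that add atoms: paraformaldehyde (formaldehyde), C=O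
Why: Crabbé homologation (Mannich reaction of the copper acetylide, then retro-imino-ene hydride transfer) turns the terminal alkyne into the terminal allene (adds C19); the bulky amine does not add to the dienone.

**Step 5 (key step)**
Reactants: 6 4-methyl-4-(penta-3,4-dien-1-yl)cyclohexa-2,5-dien-1-one
Product: 7 (3R,3aR,7aR)-7a-methyl-3-[1-(4,4,5,5-tetramethyl-1,3,2-dioxaborolan-2-yl)ethenyl]-1,2,3,3a,4,7a-hexahydro-5H-inden-5-one (cis-fused; 4β-Me, 16β-H, 7β-H)
Conditions: CuCl (5 mol%), (R,R)-Ph-BPE (6 mol%), NaOtBu (10 mol%), B2pin2 (1.2 equiv), MeOH (2 equiv), THF, 0 °C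
Reagents that add atoms: bis(pinacolato)diboron, CC1(C)OB(OC1(C)C)B1OC(C)(C)C(C)(C)O1
Why: Copper-catalysed borylative desymmetrising cyclisation: borylcupration of the allene terminus gives a 2-boryl allylcopper whose γ-carbon (C7) adds to one of the two enantiotopic enone β-carbons (C16); the tether forces cis ring fusion (C16-H syn to C4-Me), the six-membered metallo-ene-type transition state (Cu–C19–C8–C7···C16–C15) keeps C8 cis to C15 (C7-H syn to C16-H), and the chiral bisphosphine selects the enone and hence the absolute configuration.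

**Step 6**
Reactants: 7 alkenyl boronate from step 5
Product: 8 (3R,3aR,7aR)-3-(1-iodoethenyl)-7a-methyl-1,2,3,3a,4,7a-hexahydro-5H-inden-5-one
Conditions: NaI (1.5 equiv), TsN(Cl)Na·3H2O (1.5 equiv), THF/H2O 1:1, 0 °C
Reagents that add atoms: sodium iodide, [Na+].[I-]
Why: Electrophilic ipso-iododeboronation of the alkenyl boronate (iodonium generated from iodide and chloramine-T) gives the 2-iodoalkene without moving the double bond or touching C7.

**Step 7**
Reactants: 9 acrolein; 10 (E)-crotylboronic acid pinacol ester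
Product: 11 (3S,4R)-4-methylhexa-1,5-dien-3-ol
Conditions: (R)-TRIP phosphoric acid (5 mol%), toluene, −30 °C; aqueous work-up
Reagents that add atoms: none
Why: Chiral phosphoric acid-catalysed crotylboration through a closed chair (Zimmerman–Traxler) transition state: the E-crotyl geometry gives the anti OH/Me relationship and the catalyst the absolute sense (C11 S, C12 R).

**Step 8**
Reactants: 11 (3S,4R)-4-methylhexa-1,5-dien-3-ol
Product: 12 tert-butyldimethyl{[(3S,4R)-4-methylhexa-1,5-dien-3-yl]oxy}silane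
Conditions: TBSCl (1.2 equiv), imidazole (2 equiv), DMF, rt
Reagents that add atoms: tert-butyldimethylsilyl chloride, CC(C)(C)[Si](C)(C)Cl
Why: Standard silylation; the TBS ether protects C11-OH and differentiates the two vinyl groups for the next step.

**Step 9**
Reactants: 12 TBS ether of the dienol
Product: 14 (3R,4S)-4-(tert-butyldimethylsilyloxy)-3-methylhex-5-en-1-ol, via B-alkyl-9-BBN adduct 13 (not isolated)
Conditions: 9-BBN (1.0 equiv), THF, 0 °C to rt; then NaOH (aq), H2O2, 0 °C
Reagents that add atoms: hydrogen peroxide, OO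
Why: Anti-Markovnikov hydroboration–oxidation; 9-BBN takes the vinyl group next to the methyl-bearing carbon because the other one is inductively deactivated and shielded by the allylic silyloxy group.

**Step 10**
Reactants: 14 (3R,4S)-4-(tert-butyldimethylsilyloxy)-3-methylhex-5-en-1-ol
Product: 16 (3S,4R)-3-(tert-butyldimethylsilyloxy)-6,6-dimethoxy-4-methylhex-1-ene, via (3R,4S)-4-(tert-butyldimethylsilyloxy)-3-methylhex-5-enal 15 (not isolated)
Conditions: Dess–Martin periodinane (1.2 equiv), CH2Cl2, 0 °C to rt; then HC(OMe)3 (5 equiv), MeOH, PPTS (5 mol%), rt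
Reagents that add atoms: trimethyl orthoformate, COC(OC)OC
Why: Dess–Martin oxidation to the aldehyde followed in the same flask by acid-catalysed acetalisation masks the future C14 aldehyde in base-stable form.

**Step 11**
Reactants: 16 chain alkene; 8 alkenyl iodide
Product: 18 (3R,3aR,7aR)-3-[(5S,6R)-5-(tert-butyldimethylsilyloxy)-8,8-dimethoxy-6-methyloct-1-en-2-yl]-7a-methyl-1,2,3,3a,4,7a-hexahydro-5H-inden-5-one, via chain B-alkyl-9-BBN 17 (not isolated)
Conditions: 16, 9-BBN (1.3 equiv), THF, rt to 50 °C; then 8, Pd(dppf)Cl2 (5 mol%), AsPh3 (10 mol%), Cs2CO3 (3 equiv), DMF/H2O, rt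
Reagents that add atoms: none
Why: B-alkyl Suzuki–Miyaura coupling (sp3 borane with sp2 iodide) forms C8–C9 and completes the 1,1-disubstituted C8=C19 alkene; the enone, acetal and silyl ether are tolerated and no stereocentre is touched.

**Step 12**
Reactants: 18 coupled enone
Product: 20 C15-methyl enone (18 with CH3 at C15; C15 epimers), via lithium cross-conjugated dienolate 19 (not isolated)
Conditions: LiN(iPr)2 (1.1 equiv), THF, −78 °C; MeI (3 equiv), −78 to −20 °C
Reagents that add atoms: iodomethane, CI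
Why: Kinetic α′-deprotonation of the enone (the only acidic site; C4 is quaternary) and enolate methylation install the C15 methyl; the new C15 centre is transient because it becomes sp2 in step 14.

**Step 13**
Reactants: 20 C15-methyl enone
Product: 21 2β,3β-epoxy ketone
Conditions: H2O2 (30% aq, 5 equiv), NaOH (0.3 equiv), MeOH, 0 °C
Reagents that add atoms: hydrogen peroxide, OO
Why: Weitz–Scheffer nucleophilic epoxidation, selective for the enone over the unactivated methylene; hydroperoxide attacks C3 from the convex β face (opposite the cyclopentane and its α-oriented C7 side chain), setting C2 and C3.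

**Step 14**
Reactants: 21 2β,3β-epoxy ketone
Product: 22 C1 enol triflate (C1=C15 tetrasubstituted) with intact 2β,3β-epoxide
Conditions: KN(SiMe3)2 (1.2 equiv), THF, −78 to −40 °C; PhNTf2 (1.3 equiv)
Reagents that add atoms: N-phenylbis(trifluoromethanesulfonimide), O=S(=O)(N(c1ccccc1)S(=O)(=O)C(F)(F)F)C(F)(F)F
Why: Enolisation can only occur at C15 (the epoxide carbon cannot enolise), so O-triflation of the enolate gives the C1=C15 alkene and the handle for ring closure in one operation.

**Step 15**
Reactants: 22 epoxy enol triflate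
Product: 23 2α,3β-diacetoxy C1 enol triflate (C14 still the dimethyl acetal)
Conditions: Ac2O (solvent), Bu4NOAc (0.3 equiv), 80 °C
Reagents that add atoms: acetic anhydride, CC(=O)OC(C)=O
Why: Acetate-catalysed acylative epoxide opening: acetate attacks the allylic C2 in SN2 fashion (inversion, 2α-OAc; C3 is neopentyl) and the released C3 alkoxide is acetylated by the anhydride (3β-OAc), giving the trans-diacetate.

**Step 16**
Reactants: 23 diacetoxy triflate acetal
Product: 24 C14 aldehyde (2α,3β-diacetoxy C1 enol triflate, 11-OTBS)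
Conditions: PPTS (0.2 equiv), acetone/H2O 10:1, 50 °C
Reagents that add atoms: water, O
Why: Mild acid hydrolysis of the dimethyl acetal; the acetates, the enol triflate and the secondary TBS ether survive.

**Step 17**
Reactants: 24 aldehyde enol triflate
Product: 25 11-O-TBS macrocycle (target with C11-OTBS; 14S)
Conditions: CrCl2 (10 equiv), NiCl2 (0.2 equiv), DMSO/THF 3:1, 0.002 M, rt to 40 °C; aqueous work-up
Reagents that add atoms: none
Why: Intramolecular Nozaki–Hiyama–Kishi reaction: zerovalent nickel inserts into the alkenyl triflate, transmetalation gives an alkenylchromium that adds only to the aldehyde and closes the eleven-membered ring; C14 is set by the ring-constrained approach of the aldehyde (14S expected, side chain arriving from the α face).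

**Step 18**
Reactants: 25 11-O-TBS macrocycle
Product: 26 CNP0114864.2 (target)
Conditions: HF·pyridine, THF/pyridine, 0 °C to rt
Reagents that add atoms: none
Why: Fluoride cleavage of the silyl ether frees C11-OH without acetate migration or hydrolysis.

**Compound list**
1 | p-cresol | Cc1ccc(O)cc1 | starting material
2 | allyltrimethylsilane | C=CC[Si](C)(C)C | starting material
3 | 4-allyl-4-methylcyclohexa-2,5-dien-1-one | C=CCC1(C)C=CC(=O)C=C1 | intermediate
4 | 3-(1-methyl-4-oxocyclohexa-2,5-dien-1-yl)propanal | O=CCCC1(C)C=CC(=O)C=C1 | intermediate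
5 | 4-(but-3-yn-1-yl)-4-methylcyclohexa-2,5-dien-1-one | C#CCCC1(C)C=CC(=O)C=C1 | intermediate
6 | 4-methyl-4-(penta-3,4-dien-1-yl)cyclohexa-2,5-dien-1-one | C=C=CCCC1(C)C=CC(=O)C=C1 | intermediate
7 | (3R,3aR,7aR)-7a-methyl-3-[1-(pinacolboryl)ethenyl]-1,2,3,3a,4,7a-hexahydro-5H-inden-5-one | O=C1C[C@@H]2[C@H](C(=C)B3OC(C)(C)C(C)(C)O3)CC[C@]2(C)C=C1 | intermediate
8 | (3R,3aR,7aR)-3-(1-iodoethenyl)-7a-methyl-1,2,3,3a,4,7a-hexahydro-5H-inden-5-one | O=C1C[C@@H]2[C@H](C(=C)I)CC[C@]2(C)C=C1 | intermediate
9 | acrolein | C=CC=O | starting material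
10 | (E)-crotylboronic acid pinacol ester | C/C=C/CB1OC(C)(C)C(C)(C)O1 | starting material
11 | (3S,4R)-4-methylhexa-1,5-dien-3-ol | C=C[C@H](O)[C@H](C)C=C | intermediate
12 | tert-butyldimethyl{[(3S,4R)-4-methylhexa-1,5-dien-3-yl]oxy}silane | C=C[C@H](O[Si](C)(C)C(C)(C)C)[C@H](C)C=C | intermediate
13 | B-alkyl-9-BBN adduct of 12 (not isolated) | C=C[C@H](O[Si](C)(C)C(C)(C)C)[C@H](C)CCB1C2CCCC1CCC2 | intermediate
14 | (3R,4S)-4-(tert-butyldimethylsilyloxy)-3-methylhex-5-en-1-ol | C=C[C@H](O[Si](C)(C)C(C)(C)C)[C@H](C)CCO | intermediate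
15 | (3R,4S)-4-(tert-butyldimethylsilyloxy)-3-methylhex-5-enal (not isolated) | C=C[C@H](O[Si](C)(C)C(C)(C)C)[C@H](C)CC=O | intermediate
16 | (3S,4R)-3-(tert-butyldimethylsilyloxy)-6,6-dimethoxy-4-methylhex-1-ene | C=C[C@H](O[Si](C)(C)C(C)(C)C)[C@H](C)CC(OC)OC | intermediate
17 | chain B-alkyl-9-BBN from 16 (not isolated) | C1CCC2CCCC1B2CC[C@H](O[Si](C)(C)C(C)(C)C)[C@H](C)CC(OC)OC | intermediate
18 | C8–C9 coupled cis-hydrindenone (4β-Me, 16β-H, 7β-H; 11S, 12R) | O=C1C[C@@H]2[C@H](C(=C)CC[C@H](O[Si](C)(C)C(C)(C)C)[C@H](C)CC(OC)OC)CC[C@]2(C)C=C1 | intermediate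
19 | lithium dienolate of 18 (C1-OLi, C1=C15; not isolated) | [Li]OC1=C[C@@H]2[C@H](C(=C)CC[C@H](O[Si](C)(C)C(C)(C)C)[C@H](C)CC(OC)OC)CC[C@]2(C)C=C1 | intermediate
20 | C15-methyl enone (C15 epimers) | O=C1C(C)[C@@H]2[C@H](C(=C)CC[C@H](O[Si](C)(C)C(C)(C)C)[C@H](C)CC(OC)OC)CC[C@]2(C)C=C1 | intermediate
21 | 2β,3β-epoxy ketone (C15 epimers) | O=C1C(C)[C@@H]2[C@H](C(=C)CC[C@H](O[Si](C)(C)C(C)(C)C)[C@H](C)CC(OC)OC)CC[C@]2(C)[C@H]3O[C@@H]13 | intermediate
22 | C1 enol triflate with 2β,3β-epoxide | O=S(=O)(OC1=C(C)[C@@H]2[C@H](C(=C)CC[C@H](O[Si](C)(C)C(C)(C)C)[C@H](C)CC(OC)OC)CC[C@]2(C)[C@H]3O[C@@H]13)C(F)(F)F | intermediate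
23 | 2α,3β-diacetoxy C1 enol triflate, C14 dimethyl acetal | O=S(=O)(OC1=C(C)[C@@H]2[C@H](C(=C)CC[C@H](O[Si](C)(C)C(C)(C)C)[C@H](C)CC(OC)OC)CC[C@]2(C)[C@@H](OC(C)=O)[C@@H]1OC(C)=O)C(F)(F)F | intermediate
24 | 2α,3β-diacetoxy C1 enol triflate, C14 aldehyde | O=S(=O)(OC1=C(C)[C@@H]2[C@H](C(=C)CC[C@H](O[Si](C)(C)C(C)(C)C)[C@H](C)CC=O)CC[C@]2(C)[C@@H](OC(C)=O)[C@@H]1OC(C)=O)C(F)(F)F | intermediate
25 | 11-O-TBS macrocycle (14S) | C=C1CC[C@H](O[Si](C)(C)C(C)(C)C)[C@H](C)C[C@H](O)C2=C(C)[C@@H]3[C@H]1CC[C@]3(C)[C@@H](OC(C)=O)[C@@H]2OC(C)=O | intermediate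
26 | CNP0114864.2 | C=C1CC[C@H](O)[C@H](C)C[C@H](O)C2=C(C)[C@@H]3[C@H]1CC[C@]3(C)[C@@H](OC(C)=O)[C@@H]2OC(C)=O | target

**Step count and risks**
Total step count: 18. Longest linear sequence: 14 steps (steps 1–6, then 11–18, from p-cresol); the chain branch is 12 steps (7–10, then 11–18).

Three steps most likely to fail:

Step 1 (ortho attack, formal cycloaddition with the allylsilane or dienone dimerisation may erode the para-allylation of unblocked p-cresol). The fallback sets out from 1 and returns at 3, using a blocking-group approach. Bromination of 1 (Br2, CH2Cl2, 0 °C) gives 2,6-dibromo-4-methylphenol F1, whose ortho positions are closed. The same PhI(OAc)2/allyltrimethylsilane dearomatisation then gives 4-allyl-2,6-dibromo-4-methylcyclohexa-2,5-dien-1-one F2. Both alkenyl bromides are removed by palladium-catalysed formate hydrogenolysis (Pd(OAc)2, PPh3, HCO2Na, DMF, 80 °C) to give 3.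

Step 5 (the C7 configuration rests on the metallo-ene-type transition state; the wrong C7 epimer, low ee or boryl addition to the dienone are possible). The fallback sets out from 4 and returns at 8; it sets C7 by hydride delivery from palladium instead of by the allylcopper addition.
- A carbene-catalysed intramolecular Stetter reaction of 4 (chiral aminoindanol-derived triazolium salt, KN(SiMe3)2 cat., toluene) desymmetrises the dienone to the cis-fused enedione F3 (C7 ketone, C1 enone).
- Luche reduction (NaBH4, CeCl3·7H2O, MeOH, −78 °C) reduces only the conjugated C1 ketone to the allylic alcohol F4, which is silylated (TBSCl, imidazole) to the silyl ether F5.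
- 1-(Trimethylsilyl)vinyllithium adds to the C7 ketone from the convex β face and ClCO2Me traps the alkoxide as the tertiary allylic carbonate F6.
- Pd(OAc)2/PBu3 with HCO2NH4 (Tsuji formate reduction) ionises the carbonate anti to the α-oxygen and transfers hydride to C7 from the β face, giving the 1,1-disubstituted vinylsilane F7 with C7-H β.
- ICl converts the vinylsilane into the vinyl iodide F8, Bu4NF frees the allylic alcohol F9, and MnO2 reoxidises it to 8.

Step 17 (medium-ring closure at a hindered tetrasubstituted alkenyl triflate; the C14 configuration is under substrate control only). The fallback sets out from 24 and returns at 25; it moves C14 control from the C–C bond formation to a reagent-controlled reduction. The ring closure is run without regard to C14, the unwanted 14R alcohol F10 (or the epimer mixture) is oxidised with Dess–Martin periodinane to the macrocyclic C14 enone F11, and (R)-2-methyl-CBS-oxazaborolidine/BH3·SMe2 reduces it to the 14S alcohol 25.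

**Further compounds**
F1 | step 1 | 2,6-dibromo-4-methylphenol | Cc1cc(Br)c(O)c(Br)c1
F2 | step 1 | 4-allyl-2,6-dibromo-4-methylcyclohexa-2,5-dien-1-one | C=CCC1(C)C=C(Br)C(=O)C(Br)=C1
F3 | step 5 | cis-fused enedione (C7 ketone, C1 enone; 4β-Me, 16β-H) | O=C1C[C@@H]2C(=O)CC[C@]2(C)C=C1
F4 | step 5 | C1 allylic alcohol, C7 ketone (C1 epimers) | OC1C[C@@H]2C(=O)CC[C@]2(C)C=C1
F5 | step 5 | C1 O-TBS ether, C7 ketone | CC(C)(C)[Si](C)(C)OC1C[C@@H]2C(=O)CC[C@]2(C)C=C1
F6 | step 5 | C7 tertiary allylic methyl carbonate (7β-[1-(trimethylsilyl)vinyl], 7α-OCO2Me) | CC(C)(C)[Si](C)(C)OC1C[C@@H]2[C@](C(=C)[Si](C)(C)C)(OC(=O)OC)CC[C@]2(C)C=C1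
F7 | step 5 | 7α-[1-(trimethylsilyl)vinyl] 7β-H silyl ether | CC(C)(C)[Si](C)(C)OC1C[C@@H]2[C@H](C(=C)[Si](C)(C)C)CC[C@]2(C)C=C1
F8 | step 5 | 7α-(1-iodovinyl) C1 O-TBS ether | CC(C)(C)[Si](C)(C)OC1C[C@@H]2[C@H](C(=C)I)CC[C@]2(C)C=C1
F9 | step 5 | 7α-(1-iodovinyl) C1 allylic alcohol | OC1C[C@@H]2[C@H](C(=C)I)CC[C@]2(C)C=C1
F10 | step 17 | 14R epimer of 25 | C=C1CC[C@H](O[Si](C)(C)C(C)(C)C)[C@H](C)C[C@@H](O)C2=C(C)[C@@H]3[C@H]1CC[C@]3(C)[C@@H](OC(C)=O)[C@@H]2OC(C)=O
F11 | step 17 | macrocyclic C14 enone | C=C1CC[C@H](O[Si](C)(C)C(C)(C)C)[C@H](C)CC(=O)C2=C(C)[C@@H]3[C@H]1CC[C@]3(C)[C@@H](OC(C)=O)[C@@H]2OC(C)=O
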